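**Retrosynthetic overview**
1. Target 33 comes from macrocycle 31 by desilylation and MnO2 oxidation at C14. Ring A (the ten-membered carbocycle) is closed last, by ring-closing metathesis at C4=C5 of seco-triene 30.
2. 30 comes from lactone aldehyde 20, (Z)-alkenyl iodide 27 (Nozaki–Hiyama–Kishi coupling, C9–C10) and (R)-2-methylbutanoic acid 29.
3. Ring B (the α-methylene-γ-lactone) is made first, in the key step. CO2 is stitched between C11 and C6 of the open-chain iodide/chloride 14, which gives C11–C12 and O–C6 in one flask.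
4. Enabling feature: C6, the oxygen-bearing carbon of ring B, is allylic to the C4=C5 alkene of ring A and stands 1,3 (through C7) to the vinylic carbon C11. The unit C11–C7–C6 can therefore act as alkenyl anion plus π-allyl cation and take up O=C=O as the two-atom partner.
5. 14 comes from (S)-3-hydroxy-γ-butyrolactone 1 (C7, C8, C9, C11) and acrolein 3 (C5, C6 and the carbon later lost as ethene). Ring order: B, then A.

Key step: step 10

Remark on numbering: germacranolide locants are used throughout. C6 is the lactone carbinol, C7 the ring fusion, C8 the free carbinol and C9 the acyloxy carbon. C10=C1 carries C14 (the CHO), followed by C2 and C3. C4=C5 carries C15 (the CH3). C11 is the α-carbon of the lactone, C12 its carbonyl and C13 the exocyclic CH2. TBS = tert-butyldimethylsilyl, TES = triethylsilyl.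
Remark on supply: (R)-2-methylbutanoic acid 29 is taken as commercially available in enantiopure form.

Step 1
Reactants: 1 (S)-3-hydroxy-γ-butyrolactone
Product: 2 (4S)-4-(TBS-oxy)dihydrofuran-2(3H)-one
Conditions: TBSCl, imidazole, DMF, rt
Reagents that add atoms: tert-butyldimethylsilyl chloride, C[Si](C)(Cl)C(C)(C)C
Why: Silyl ether formation on the only hydroxyl group; the C8 stereocentre is taken unchanged from the chiral pool.

Step 2
Reactants: 2 (4S)-4-(TBS-oxy)dihydrofuran-2(3H)-one; 3 acrolein
Product: 5 (3S,4S)-3-(1-hydroxyprop-2-en-1-yl)-4-(TBS-oxy)dihydrofuran-2(3H)-one (C6 epimers), via lithium enolate 4 (not isolated)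
Conditions: LDA, THF, −78 °C; acrolein, −78 °C; AcOH quench
Reagents that add atoms: none
Why: Lithium enolate aldol addition (1,2-addition to the enal), in which the aldehyde approaches the ring enolate anti to the C8 silyloxy group and so sets C7 trans to it, the low temperature holds back β-elimination, and the C6 carbinol configuration does not matter because step 9 erases it.

Step 3
Reactants: 5 aldol adduct
Product: 6 (3S,4S)-4-(TBS-oxy)-3-[1-(TES-oxy)prop-2-en-1-yl]dihydrofuran-2(3H)-one (C6 epimers)
Conditions: TESCl, imidazole, CH2Cl2, 0 °C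
Reagents that add atoms: chlorotriethylsilane, CC[Si](Cl)(CC)CC
Why: Silyl ether formation; the more labile TES group masks O6 through the reducing and basic steps and can later be removed beside the TBS ethers.

Step 4
Reactants: 6 TES-protected lactone
Product: 7 (3S,4S)-4-(TBS-oxy)-3-[1-(TES-oxy)prop-2-en-1-yl]oxolan-2-ol (lactol, anomers)
Conditions: DIBAL-H, CH2Cl2, −78 °C; H2O
Reagents that add atoms: none
Why: Partial lactone reduction with DIBAL-H stops at the tetrahedral aluminium acetal at −78 °C and gives the lactol on hydrolysis without touching C7 or C8.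

Step 5
Reactants: 7 lactol
Product: 8 (2S,3S)-2-(TBS-oxy)-3-ethynyl-4-(TES-oxy)hex-5-en-1-ol (C6 epimers)
Conditions: dimethyl (1-diazo-2-oxopropyl)phosphonate, K2CO3, MeOH, rt
Reagents that add atoms: dimethyl (1-diazo-2-oxopropyl)phosphonate, CC(=O)C(=[N+]=[N-])P(=O)(OC)OC
Why: Ohira–Bestmann homologation acts on the open hydroxy-aldehyde form of the lactol, turns C11 into a terminal alkyne (C13 comes from the reagent) and frees O9, and a possible TBS shift between O8 and O9 is harmless because step 6 silylates whichever hydroxyl remains.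

Step 6
Reactants: 8 alkynol
Product: 9 (2S,3S)-1,2-bis(TBS-oxy)-3-ethynyl-4-(TES-oxy)hex-5-ene (C6 epimers)
Conditions: TBSCl, imidazole, DMF, rt
Reagents that add atoms: tert-butyldimethylsilyl chloride, C[Si](C)(Cl)C(C)(C)C
Why: Silyl ether formation on the only free hydroxyl group.

Step 7
Reactants: 9 trisilylated enyne
Product: 11 (2S,3S)-1,2-bis(TBS-oxy)-3-(1-iodoethenyl)-4-(TES-oxy)hex-5-ene (C6 epimers), via alkenylborane 10 (not isolated)
Conditions: B-iodo-9-BBN, pentane, −20 °C; AcOH, 0 °C
Reagents that add atoms: B-iodo-9-borabicyclo[3.3.1]nonane, IB1C2CCCC1CCC2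
Why: Haloboration of the terminal alkyne places boron on C13 and iodine on C11 (Markovnikov sense) and leaves the monosubstituted alkene alone, and protodeboronation with acetic acid then gives the 2-iodo-1-alkene.

Step 8
Reactants: 11 iodoalkene TES ether
Product: 12 (4S,5S)-5,6-bis(TBS-oxy)-4-(1-iodoethenyl)hex-1-en-3-ol (C6 epimers)
Conditions: PPTS (cat.), MeOH/CH2Cl2, 0 °C
Reagents that add atoms: none
Why: Acid-catalysed methanolysis distinguishes silyl ethers by size, so the secondary TES ether should fall well before the TBS ethers.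

Step 9
Reactants: 12 allylic alcohol
Product: 14 (2E,4S,5S)-5,6-bis(TBS-oxy)-1-chloro-4-(1-iodoethenyl)hex-2-ene, via allylic mesylate 13 (not isolated)
Conditions: MsCl, Et3N, CH2Cl2, −20 °C; LiCl, DMF, rt
Reagents that add atoms: lithium chloride, [Li+].[Cl-]
Why: Mesylation and chloride displacement with allylic transposition (SN2′), in which direct attack at C6 is blocked by the branched C7, chloride exchange equilibrates the allylic chlorides toward the primary E isomer with the internal alkene, and the C6 stereocentre is deliberately erased.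

Step 10
Reactants: 14 (2E,4S,5S)-5,6-bis(TBS-oxy)-1-chloro-4-(1-iodoethenyl)hex-2-ene; 15 carbon dioxide
Product: 18 (4S,5R)-4-[(1S)-1,2-bis(TBS-oxy)ethyl]-5-ethenyl-3-methylidenedihydrofuran-2(3H)-one, via alkenyllithium 16 (not isolated), via lithium acrylate 17 (not isolated)
Conditions: t-BuLi (2.0 equiv), Et2O, −78 °C; CO2 (1 atm), −78 → 0 °C; Pd(PPh3)4 (5 mol %), DMF, 0 → 40 °C
Reagents that add atoms: none
Why: Iodine–lithium exchange on 14 outruns attack on the allylic chloride, and alkenyllithium 16 cannot cyclise on itself (closure at the CH2Cl carbon would put the E alkene C5=C6 into a five-membered ring, closure at C6 would give a methylenecyclopropane), so CO2 captures it as lithium acrylate 17 and makes C11–C12. Pd(PPh3)4 then ionises the allylic chloride to a π-allyl complex of divalent palladium spanning C6, C5 and the terminal carbon, the tethered carboxylate oxygen attacks C6 to make O–C6, and zerovalent palladium and LiCl are released while the alkene moves to the terminal position. The closest known reaction types are the carboxylation of alkenyllithium reagents with CO2 and the palladium-catalysed allylic substitution by an internal carboxylate that gives γ-vinyl-γ-butyrolactones; taken together the flask performs a formal [3+2] annulation of CO2 onto C11–C7–C6, the bond pattern of the palladium-catalysed lactone-forming telomerisation of butadiene with CO2. Ring B closes in the 5-exo mode, since attack at the other allyl terminus would need an E alkene inside a seven-membered lactone. The new stereocentre C6 is controlled by C7: the vinyl group settles trans to the bulky C8 side chain in the cyclisation transition state, and because zerovalent palladium can re-ionise the allylic lactone the trans isomer is also the thermodynamic end point, so neither the C6 epimer mixture of 12 nor any secondary chloride in 14 matters. The step needs chemoselectivity (exchange before substitution, carboxylation before ionisation) and regioselectivity (C6 over the terminal carbon), which are secured by the order of addition, the E geometry of the allylic chloride and the 1,3-relation of C11 and C6.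

Step 11
Reactants: 18 bis-TBS lactone
Product: 19 (4S,5R)-4-[(1S)-1-(TBS-oxy)-2-hydroxyethyl]-5-ethenyl-3-methylidenedihydrofuran-2(3H)-one
Conditions: CSA (cat.), MeOH/CH2Cl2, 0 °C
Reagents that add atoms: none
Why: Acid-catalysed methanolysis removes the unhindered primary TBS ether at O9 faster than the secondary one at O8, which is flanked by ring B.

Step 12
Reactants: 19 primary alcohol
Product: 20 (2S)-2-(TBS-oxy)-2-[(2R,3S)-2-ethenyl-4-methylidene-5-oxooxolan-3-yl]acetaldehyde
Conditions: Dess–Martin periodinane, CH2Cl2, rt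
Reagents that add atoms: none
Why: Dess–Martin oxidation is mild enough to keep the α-silyloxy aldehyde configurationally intact and the acrylate untouched.

Step 13
Reactants: 21 ethyl 4-methylpent-4-enoate
Product: 22 4-methylpent-4-enal
Conditions: DIBAL-H (1.05 equiv), CH2Cl2, −78 °C; H2O
Reagents that add atoms: none
Why: DIBAL-H reduction of an ester stops at the aldehyde stage at −78 °C through the stable tetrahedral aluminium intermediate.

Step 14
Reactants: 22 4-methylpent-4-enal; 23 ethyl (triphenylphosphoranylidene)acetate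
Product: 25 ethyl (2Z)-2-iodo-6-methylhepta-2,6-dienoate, via iodo ylide 24 (not isolated)
Conditions: NIS, CH2Cl2, −20 °C; then 22, rt
Reagents that add atoms: N-iodosuccinimide, O=C1CCC(=O)N1I
Why: Wittig olefination with a stabilised α-iodo ylide formed in situ by iodination of 23; such ylides put the aldehyde chain cis to iodine and trans to the ester, which is the C1=C10 geometry of the target.

Step 15
Reactants: 25 iodo dienoate
Product: 26 (2Z)-2-iodo-6-methylhepta-2,6-dien-1-ol
Conditions: DIBAL-H (2.2 equiv), CH2Cl2, −78 °C; H2O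
Reagents that add atoms: none
Why: DIBAL-H reduces the conjugated ester in 1,2-fashion to the allylic alcohol and leaves the alkenyl iodide and its geometry untouched.

Step 16
Reactants: 26 iodo dienol
Product: 27 (2Z)-1-(TBS-oxy)-2-iodo-6-methylhepta-2,6-diene
Conditions: TBSCl, imidazole, DMF, rt
Reagents that add atoms: tert-butyldimethylsilyl chloride, C[Si](C)(Cl)C(C)(C)C
Why: Silyl ether formation on the only hydroxyl group (the future C14 oxygen).

Step 17
Reactants: 20 lactone aldehyde; 27 (Z)-alkenyl iodide
Product: 28 seco-alcohol (6R,7S,8S,9R): ring B lactone carrying at C7 the chain C8H(OTBS)–C9H(OH)–C10(CH2OTBS)=C1H–CH2CH2–C(CH3)=CH2, with C9 and C2 cis on C10=C1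
Conditions: CrCl2 (4 equiv), NiCl2 (1 mol %), DMSO, rt
Reagents that add atoms: none
Why: Nozaki–Hiyama–Kishi coupling forms the alkenylchromium reagent with retention of alkene geometry and adds it to the aldehyde only (lactone and acrylate are spectators), and Felkin–Anh attack anti to the C8 silyloxy group should set C9 in the 8,9-anti sense.

Step 18
Reactants: 28 seco-alcohol; 29 (R)-2-methylbutanoic acid
Product: 30 seco-ester (6R,7S,8S,9R,2′R): 28 acylated at O9 with the (R)-2-methylbutanoyl group
Conditions: DCC, DMAP (cat.), CH2Cl2, 0 °C → rt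
Reagents that add atoms: none
Why: Steglich esterification of the only free hydroxyl; activation as the acylpyridinium species is mild enough to keep the α-stereocentre of 29.

Step 19
Reactants: 30 seco-ester
Product: 31 macrocycle (6R,7S,8S,9R,2′R): 8-O-TBS, 14-O-TBS germacra-1(10),4,11(13)-trien-12,6-olide with both ring alkenes ring-cis
Conditions: second-generation Hoveyda–Grubbs catalyst (10 mol %), 1,4-benzoquinone (20 mol %), toluene (0.5 mM), 80 °C
Reagents that add atoms: none
Why: Ring-closing metathesis between the C5 vinyl group and the C4 isopropenyl group closes ring A, the ring-cis (Z) trisubstituted alkene is expected because a ring-trans alkene next to the trans-fused lactone and the cis C1=C10 alkene would be far more strained, and the trisubstituted C1=C10 and electron-poor C11=C13 alkenes stay out of the reaction.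

Step 20
Reactants: 31 bis-TBS macrocycle
Product: 32 8,14-diol (6R,7R,8S,9R,2′R)
Conditions: HF·pyridine, THF, 0 °C → rt
Reagents that add atoms: none
Why: Fluoride-mediated desilylation under slightly acidic conditions removes both TBS groups without acyl migration from O9 to O8, translactonisation or conjugate addition to the acrylate.

Step 21
Reactants: 32 8,14-diol
Product: 33 CNP0256845.2, (6R,7R,8S,9R)-8-hydroxy-9-[(2R)-2-methylbutanoyloxy]-14-oxogermacra-1(10)E,4Z,11(13)-trien-12,6-olide
Conditions: MnO2 (20 equiv), CH2Cl2, rt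
Reagents that add atoms: none
Why: MnO2 oxidises only the primary allylic alcohol at C14 to the enal; the saturated secondary C8 hydroxyl is inert.

**Compound list**
1 | (S)-3-hydroxy-γ-butyrolactone | O=C1C[C@H](O)CO1 | starting material
2 | (4S)-4-(TBS-oxy)dihydrofuran-2(3H)-one | O=C1C[C@H](O[Si](C)(C)C(C)(C)C)CO1 | intermediate
3 | acrolein | C=CC=O | starting material
4 | lithium enolate of 2 | [Li]OC1=C[C@H](O[Si](C)(C)C(C)(C)C)CO1 | intermediate
5 | (3S,4S)-3-(1-hydroxyprop-2-en-1-yl)-4-(TBS-oxy)dihydrofuran-2(3H)-one, C6 epimers | O=C1[C@@H](C(O)C=C)[C@H](O[Si](C)(C)C(C)(C)C)CO1 | intermediate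
6 | TES ether of 5 | O=C1[C@@H](C(O[Si](CC)(CC)CC)C=C)[C@H](O[Si](C)(C)C(C)(C)C)CO1 | intermediate
7 | lactol from 6 | OC1[C@@H](C(O[Si](CC)(CC)CC)C=C)[C@H](O[Si](C)(C)C(C)(C)C)CO1 | intermediate
8 | (2S,3S)-2-(TBS-oxy)-3-ethynyl-4-(TES-oxy)hex-5-en-1-ol | C#C[C@@H](C(O[Si](CC)(CC)CC)C=C)[C@H](O[Si](C)(C)C(C)(C)C)CO | intermediate
9 | (2S,3S)-1,2-bis(TBS-oxy)-3-ethynyl-4-(TES-oxy)hex-5-ene | C#C[C@@H](C(O[Si](CC)(CC)CC)C=C)[C@H](O[Si](C)(C)C(C)(C)C)CO[Si](C)(C)C(C)(C)C | intermediate
10 | (Z)-2-iodoalkenyl-9-BBN from 9 (B on C13, I on C11, cis) | I/C([C@@H](C(O[Si](CC)(CC)CC)C=C)[C@H](O[Si](C)(C)C(C)(C)C)CO[Si](C)(C)C(C)(C)C)=C\B1C2CCCC1CCC2 | intermediate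
11 | (2S,3S)-1,2-bis(TBS-oxy)-3-(1-iodoethenyl)-4-(TES-oxy)hex-5-ene | C=C(I)[C@@H](C(O[Si](CC)(CC)CC)C=C)[C@H](O[Si](C)(C)C(C)(C)C)CO[Si](C)(C)C(C)(C)C | intermediate
12 | (4S,5S)-5,6-bis(TBS-oxy)-4-(1-iodoethenyl)hex-1-en-3-ol, C6 epimers | C=C(I)[C@@H](C(O)C=C)[C@H](O[Si](C)(C)C(C)(C)C)CO[Si](C)(C)C(C)(C)C | intermediate
13 | methanesulfonate of 12 | C=C(I)[C@@H](C(OS(C)(=O)=O)C=C)[C@H](O[Si](C)(C)C(C)(C)C)CO[Si](C)(C)C(C)(C)C | intermediate
14 | (2E,4S,5S)-5,6-bis(TBS-oxy)-1-chloro-4-(1-iodoethenyl)hex-2-ene | C=C(I)[C@@H](/C=C/CCl)[C@H](O[Si](C)(C)C(C)(C)C)CO[Si](C)(C)C(C)(C)C | intermediate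
15 | carbon dioxide | O=C=O | starting material
16 | alkenyllithium from 14 (Li on C11) | [Li]C(=C)[C@@H](/C=C/CCl)[C@H](O[Si](C)(C)C(C)(C)C)CO[Si](C)(C)C(C)(C)C | intermediate
17 | lithium 2-substituted acrylate from 16 and 15 | [Li+].[O-]C(=O)C(=C)[C@@H](/C=C/CCl)[C@H](O[Si](C)(C)C(C)(C)C)CO[Si](C)(C)C(C)(C)C | intermediate
18 | (4S,5R)-4-[(1S)-1,2-bis(TBS-oxy)ethyl]-5-ethenyl-3-methylidenedihydrofuran-2(3H)-one | C=C1C(=O)O[C@H](C=C)[C@H]1[C@H](O[Si](C)(C)C(C)(C)C)CO[Si](C)(C)C(C)(C)C | intermediate
19 | (4S,5R)-4-[(1S)-1-(TBS-oxy)-2-hydroxyethyl]-5-ethenyl-3-methylidenedihydrofuran-2(3H)-one | C=C1C(=O)O[C@H](C=C)[C@H]1[C@H](O[Si](C)(C)C(C)(C)C)CO | intermediate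
20 | (2S)-2-(TBS-oxy)-2-[(2R,3S)-2-ethenyl-4-methylidene-5-oxooxolan-3-yl]acetaldehyde | C=C1C(=O)O[C@H](C=C)[C@H]1[C@H](O[Si](C)(C)C(C)(C)C)C=O | intermediate
21 | ethyl 4-methylpent-4-enoate | C=C(C)CCC(=O)OCC | starting material
22 | 4-methylpent-4-enal | C=C(C)CCC=O | intermediate
23 | ethyl (triphenylphosphoranylidene)acetate | CCOC(=O)C=P(c1ccccc1)(c1ccccc1)c1ccccc1 | starting material
24 | ethyl iodo(triphenylphosphoranylidene)acetate | CCOC(=O)C(I)=P(c1ccccc1)(c1ccccc1)c1ccccc1 | intermediate
25 | ethyl (2Z)-2-iodo-6-methylhepta-2,6-dienoate | C=C(C)CC/C=C(/C(=O)OCC)I | intermediate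
26 | (2Z)-2-iodo-6-methylhepta-2,6-dien-1-ol | C=C(C)CC/C=C(/CO)I | intermediate
27 | (2Z)-1-(TBS-oxy)-2-iodo-6-methylhepta-2,6-diene | C=C(C)CC/C=C(/CO[Si](C)(C)C(C)(C)C)I | intermediate
28 | seco-alcohol (6R,7S,8S,9R) | C=C1C(=O)O[C@H](C=C)[C@H]1[C@H](O[Si](C)(C)C(C)(C)C)[C@H](O)/C(CO[Si](C)(C)C(C)(C)C)=C\CCC(C)=C | intermediate
29 | (R)-2-methylbutanoic acid | OC(=O)[C@H](C)CC | starting material
30 | seco-ester (6R,7S,8S,9R,2′R) | C=C1C(=O)O[C@H](C=C)[C@H]1[C@H](O[Si](C)(C)C(C)(C)C)[C@H](OC(=O)[C@H](C)CC)/C(CO[Si](C)(C)C(C)(C)C)=C\CCC(C)=C | intermediate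
31 | 8,14-bis-O-TBS macrocycle | C=C1C(=O)O[C@@H]2/C=C(/C)CC/C=C(/CO[Si](C)(C)C(C)(C)C)[C@@H](OC(=O)[C@H](C)CC)[C@@H](O[Si](C)(C)C(C)(C)C)[C@@H]12 | intermediate
32 | 8,14-diol | C=C1C(=O)O[C@@H]2/C=C(/C)CC/C=C(/CO)[C@@H](OC(=O)[C@H](C)CC)[C@@H](O)[C@@H]12 | intermediate
33 | CNP0256845.2 | C=C1C(=O)O[C@@H]2/C=C(/C)CC/C=C(/C=O)[C@@H](OC(=O)[C@H](C)CC)[C@@H](O)[C@@H]12 | target

**Step count**
Total step count: 21. Longest linear sequence: 17 (steps 1–12 and 17–21).

**Steps most likely to fail**

Step 10. Three processes could spoil it: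
- The organolithium reagents may attack the allylic chloride.
- A proton may be transferred from the doubly allylic C7–H.
- The π-allyl complex may lose a β-hydride toward a triene instead of closing the C–O bond.

The fallback builds the lactone by carbonylation with CO and keeps the C6 oxygen of the aldol. It sets out from 12. Dess–Martin oxidation gives the vinyl ketone F1. Corey–Bakshi–Shibata reduction, with the catalyst enantiomer matched to the (6R)-carbinol, gives the single allylic alcohol F2. Carbonylative lactonisation of the 2-iodoalkene (Pd(PPh3)4, CO at 1 atm, K2CO3, THF, 60 °C) then closes ring B with retention at C6. The fallback comes back to the route at 18.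

Step 19. The hindered 1,1-disubstituted alkene may engage too slowly, so that oligomerisation through the vinyl group takes over. Closure to the ring-trans alkene is also possible. The fallback closes the ring on a substrate with an sp2 carbon at C9 and sets C9 afterwards on the ring. It sets out from 28. Dess–Martin oxidation gives the open-chain enone F4, in which the bulky sp3 centre next to C10 is gone. Ring-closing metathesis gives the macrocyclic dienone F5. Corey–Bakshi–Shibata reduction gives the macrocyclic (9R)-alcohol F6. Steglich esterification with 29 brings the fallback back to the route at 31.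

Step 17. Facial selectivity at the aldehyde may be poor, because the C7 branch can work against the Felkin–Anh preference. The fallback uses both epimers in a stereoconvergent way. It sets out from 20, coupled with 27 as in step 17. The (9S)-alcohol F3 is separated from 28 and esterified with 29 under Mitsunobu conditions (PPh3, DIAD, toluene, 0 °C) with inversion at C9. It comes back to the route at 30.

**Further compounds**
F1 | step 10 | (4R,5S)-5,6-bis(TBS-oxy)-4-(1-iodoethenyl)hex-1-en-3-one | C=C(I)[C@@H](C(=O)C=C)[C@H](O[Si](C)(C)C(C)(C)C)CO[Si](C)(C)C(C)(C)C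
F2 | step 10 | (3R,4S,5S)-5,6-bis(TBS-oxy)-4-(1-iodoethenyl)hex-1-en-3-ol | C=C(I)[C@@H]([C@H](O)C=C)[C@H](O[Si](C)(C)C(C)(C)C)CO[Si](C)(C)C(C)(C)C
F3 | step 17 | 9-epimer of seco-alcohol 28 (6R,7S,8S,9S) | C=C1C(=O)O[C@H](C=C)[C@H]1[C@H](O[Si](C)(C)C(C)(C)C)[C@@H](O)/C(CO[Si](C)(C)C(C)(C)C)=C\CCC(C)=C
F4 | step 19 | open-chain C9 enone from 28 | C=C1C(=O)O[C@H](C=C)[C@H]1[C@H](O[Si](C)(C)C(C)(C)C)C(=O)/C(CO[Si](C)(C)C(C)(C)C)=C\CCC(C)=C
F5 | step 19 | macrocyclic C9 dienone, 8,14-bis-O-TBS | C=C1C(=O)O[C@@H]2/C=C(/C)CC/C=C(/CO[Si](C)(C)C(C)(C)C)C(=O)[C@@H](O[Si](C)(C)C(C)(C)C)[C@@H]12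
F6 | step 19 | macrocyclic (9R)-alcohol, 8,14-bis-O-TBS | C=C1C(=O)O[C@@H]2/C=C(/C)CC/C=C(/CO[Si](C)(C)C(C)(C)C)[C@@H](O)[C@@H](O[Si](C)(C)C(C)(C)C)[C@@H]12
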